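## Analysis of the target

Polyketide numbering is used throughout. C1 is the lactone carbonyl, C2 the CH2, C3 the CH–O, C4 the C(CH3)–O, C5 the ring CH2, C6 the C(CH3)(alkyl)–O, and C7–C22 the unbranched chain. O-a is the peroxide oxygen on C3, O-b the one on C6, and O4 the ring oxygen of the lactone.

- **Ring system.** A 1,2-dioxane (ring A: O-a, O-b, C6, C5, C4, C3) is cis-fused along C3–C4 to a γ-butyrolactone (ring B: C1, C2, C3, C4, O4).
- **Configuration.** The SMILES reads as (3S,4S,6R). H3, the C4 methyl and the C6 methyl lie on one face of ring A. C2, O4 and the hexadecyl chain lie on the other face. In the chair with the C4 methyl equatorial, the chain is axial and syn to the axial O4.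
- **Relations between the centres.** C3 and C4 are tied together by the cis fusion. C6 is insulated from them by C5 and by the O–O bond, and its two exocyclic groups, CH3 and CH2R, are almost equal in size. Any method that must tell them apart by bulk, or that passes through a C6 radical or free cation, should give both epimers.
- **Sensitive groups.** The O–O bond excludes low-valent metals, hydrogenation catalysts, phosphines, hydrides and organometallic reagents late in the route. H3 and the acidic C2 protons open Kornblum–DeLaMare and retro-Michael pathways under base.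
- **The feature exploited.** C6 of ring A is bound to O-b and otherwise only to carbon. It is therefore the adduct of a carbon nucleophile to the cyclic peroxycarbenium ion C6=O-b(+)–O-a. It stands 1,3 to C4, whose two substituents (O4 and CH3) differ strongly. C6 can thus be set by the order in which its two carbon groups arrive, not by their size.

## Retrosynthetic reasoning

**16 ⇒ 15 ⇒ 13 + 14 (cut C8–C9).** The saturated chain has no function to build on. It is cut two bonds away from C6, so that the group that must be delivered to C6 shrinks to an allyl unit. The forward steps are a cross-metathesis of 13 with 14 and a metal-free hydrogen transfer to 15. Both must leave the O–O bond alone, and neither touches a stereocentre.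

**13 ⇒ 10 + 11 via 12 (cut C6–C7, the key disconnection).** The skeleton is cut at the peroxide-bearing quaternary carbon, with both rings and the O–O bond already in place.
- In 12 the methyl group is already on C6 and the chain comes in as the nucleophile 11.
- Axial attack on the half-chair of 12 with O4 pseudoaxial puts the new C–C bond syn to O4. This is exactly the arrangement in 16.
- The cut removes the hardest stereochemical problem, makes the configuration of C6 in 10 irrelevant, and reduces the precursor to a C9 bicycle without a chain.
- Cutting C6–CH3 instead would give the C6 epimer by the same logic.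

**10 ⇒ 6 via 7, 8, 9 (cut C6–O-b, O-a–C3 and O4–C1).** C6 of 10 is at the ketone oxidation level, so the peroxide need not be carried into the route. Ozonolysis of the 1,1-disubstituted alkene of 6 in an alcohol solvent gives carbonyl oxide 7. Trapped as 8, this already holds both peroxide oxygens on C6. Oxa-Michael addition to C3 closes ring A (9), and lactonisation closes ring B. One operation turns an acyclic C10 ester into the bicycle and sets C3 from C4.

**6 ⇒ 3 + 4 (cut C4–C5).** Only C4 needs absolute control. It is a tertiary carbinol flanked by a methyl and an alkenyl group, a pair that a catalytic asymmetric allylboration of a methyl ketone distinguishes well. Ketone 4 already holds C1–C4 with the acceptor for the later Michael step. Boronate 3 brings C5, C6 and the future C6 methyl.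

**3 ⇒ 1 + 2.** The boronate is made from the commercial Grignard reagent and the commercial borate.

## Alternatives that were turned down

Alternative 1: the textbook route.
- Disconnection: O-a–C3, by intramolecular oxa-Michael addition of a C6 tertiary hydroperoxide to a C4-configured butenolide.
- Forward key steps: aerobic cobalt-catalysed hydroperoxysilylation (Mukaiyama–Isayama) of alkene (S)-5-methyl-5-(2-methylideneoctadecyl)furan-2(5H)-one A1 gives hydroperoxide A2. Base then closes ring A.
- Reason for rejection: the C6–O bond forms when a planar, freely rotating tertiary radical captures oxygen three atoms away from C4. CH3 and CH2R offer no facial bias. Both C6 epimers are expected, so half of an advanced C24 intermediate is lost and must be separated at the very end. A1 also carries the chain from the start and needs a longer preparation than the whole route below.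

Alternative 2: [4+2] photooxygenation.
- Disconnection: both C–O bonds of the peroxide.
- Forward key steps: dye-sensitised photooxygenation of (3E,5E)-4,6-dimethyldocosa-3,5-dienoic acid A3 gives endoperoxide acid A4. Halolactonisation onto C4=C5 and radical dehalogenation at C5 follow. Suprafacial addition translates the diene geometry into the correct C3/C6 relation, and lactone closure sets C4.
- Reasons for rejection:
  - A3 is achiral and nothing chooses between its two faces, so A4 is racemic and a resolution costs half the material.
  - The methyl group on the inside of C6 disfavours the s-cis conformer, so the ene reaction at three allylic positions competes.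
  - The C5 radical of the last step is β to O-b and can attack it with loss of the O–O bond.

Alternative 3: invertive perhydrolysis of an oxetane.
- Disconnection: C6–O-b, by acid-mediated opening of the enantioenriched oxetane (S)-2-hexadecyl-2-methyloxetane A5 to (R)-3-hydroperoxy-3-methylnonadecan-1-ol A6. The hydroperoxide is then protected, C4 oxidised, C1–C4 built up, and the route ends as in Alternative 1.
- Reasons for rejection:
  - C6 is set by reagent control, but C4 needs a second, independent asymmetric step, because 1,3-induction from C6 fails for the same CH3/CH2R reason.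
  - Carbon nucleophiles must be added next to an O–O bond.
  - Substitution at a tertiary centre has cationic character that can erode the configuration.
  - The sequence is linear and roughly twice as long.

Key step: step 4

Assumption: the (S)-enantiomer of the diol catalyst in step 2 is taken to deliver the methallyl group to the Si face of ketone 4. If the sense is the opposite, the equally available (R)-diol is used and nothing else changes.

Remark: 15 is expected as an E/Z mixture (E drawn). The geometry is erased in step 6. All peroxidic compounds are handled cold, behind a shield, and are never distilled.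

## Steps

Step 1
Reactants: 1 2-methylallylmagnesium chloride; 2 triisopropyl borate
Product: 3 diisopropyl (2-methylallyl)boronate
Conditions: Et2O/THF, −78 °C to rt; HCl (1 equiv, in Et2O), 0 °C; filtration and distillation under Ar
Reagents that add atoms: none
Why: The allylic Grignard reagent adds to the borate to give an ate complex, which anhydrous HCl collapses to the boronic ester; this is the standard preparation of allylboronates and creates no stereocentre.

Step 2
Reactants: 3 diisopropyl (2-methylallyl)boronate; 4 methyl (E)-4-oxopent-2-enoate
Product: 6 methyl (S,E)-4-hydroxy-4,6-dimethylhepta-2,6-dienoate, via borate ester 5 (not isolated)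
Conditions: (S)-3,3'-dibromo-BINOL (15 mol %), PhCF3/toluene 3:1, −35 °C; aq. NH4Cl work-up
Reagents that add atoms: none
Why: This is a diol-catalysed asymmetric allylboration of a methyl ketone: exchange of one isopropoxy group for the binaphthol gives a more Lewis acidic chiral boronate that reacts strictly 1,2 through a closed chair with the alkenyl group equatorial and the methyl group axial. The catalyst selects the Si face and sets C4 as S; methallyl reagents and alkenyl methyl ketones both lie within the known scope of this reaction type.

Step 3
Reactants: 6 methyl (S,E)-4-hydroxy-4,6-dimethylhepta-2,6-dienoate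
Product: 10 (4aS,7aS)-3-methoxy-3,4a-dimethyl-4,4a,7,7a-tetrahydro-3H-furo[3,2-c][1,2]dioxin-6-one (bicyclic peroxyketal; both C6 epimers), via carbonyl oxide 7 (not isolated), via hydroperoxy ketal 8 (not isolated), via dioxane hydroxy ester 9 (not isolated)
Conditions: O3/O2, CH2Cl2/MeOH 3:1, −78 °C, Sudan Red 7B end point; Ar purge, solvent exchange below 0 °C; Et2NH (0.3 equiv), CF3CH2OH, 0 °C to rt
Reagents that add atoms: ozone, [O-][O+]=O; methanol, CO
Why: Ozone selects the electron-rich 1,1-disubstituted alkene over the enoate, the primary ozonide cleaves to the more substituted carbonyl oxide 7 (Criegee mechanism), and methanol traps it as 8, so both peroxide oxygens come from ozone. The amine then triggers the 6-exo-trig oxa-Michael addition of the OOH group to C3 (known for hydroperoxy ketals tethered to enoates) to give 9, and the C4 hydroxyl closes ring B on the ester. C3 is set by the ring fusion, because the addition is reversible, only the cis hydroxy ester lactonises without strain, and a trans lactone would revert by E1cB to a butenolide that can re-close only cis; C6 may stay a mixture because step 4 erases it.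

Step 4
Reactants: 10 bicyclic peroxyketal (both C6 epimers); 11 allyltrimethylsilane
Product: 13 (3R,4aS,7aS)-3-allyl-3,4a-dimethyl-4,4a,7,7a-tetrahydro-3H-furo[3,2-c][1,2]dioxin-6-one, via peroxycarbenium triflate 12 (not isolated)
Conditions: 11 (3 equiv), TMSOTf (0.3 equiv), CH2Cl2, −78 °C; cold sat. aq. NaHCO3 quench
Reagents that add atoms: none
Why: TMSOTf silylates the exocyclic methoxy group of 10 and expels it, which leaves the cyclic peroxycarbenium ion 12 (C6=O-b(+)–O-a) from either C6 epimer, so both converge. The π-nucleophile 11 attacks C6 and loss of the silyl group from the β-silyl cation returns the catalyst; this is a Hosomi–Sakurai reaction of a monoperoxyketal, a reaction type established for 3-alkoxy-1,2-dioxolanes and 3-alkoxy-1,2-dioxanes, including ketone-derived ones that give fully substituted carbons. No ring is closed: rings A and B and the O–O bond are carried through and only C6–C7 is formed. C6 is the only new stereocentre and is under stereoelectronic control, since a six-membered oxocarbenium-type ion is attacked along the axial trajectory that leads directly to a chair. Of the two half-chairs of 12, the one with the C4 methyl pseudoequatorial, O4 pseudoaxial and C2 equatorial is favoured (smaller group axial, C–O dipole near the cationic centre), and axial attack on it brings the allyl group in syn to O4, whereas the other half-chair would force the nucleophile past a syn-axial methyl group. The allyl group should therefore end up cis to O4 and C2 and the C6 methyl cis to the C4 methyl, which is the 6R configuration of 16; the choice rests on which carbon group is already on C6 and not on a size difference between methyl and a long chain. The step needs exocyclic rather than endocyclic C–O ionisation and no O–O heterolysis: endocyclic opening is reversible and re-closes, while the low temperature, the sub-stoichiometric silyl Lewis acid and the excess of a fast nucleophile keep the lifetime of 12 short.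

Step 5
Reactants: 13 allyl bicycle; 14 1-pentadecene
Product: 15 (3R,4aS,7aS)-3-[(E)-hexadec-2-en-1-yl]-3,4a-dimethyl-4,4a,7,7a-tetrahydro-3H-furo[3,2-c][1,2]dioxin-6-one
Conditions: 14 (4 equiv), second-generation Hoveyda–Grubbs catalyst RuCl2(H2IMes)(=CH-C6H4-2-OiPr) (5 mol %), CH2Cl2, 40 °C
Reagents that add atoms: none
Why: This is an olefin cross-metathesis between two unhindered terminal alkenes, driven by loss of ethene and by the excess of 14. A phosphine-free ruthenium carbene is chosen because phosphines deoxygenate peroxides, and dialkyl peroxides are known to tolerate such catalysts.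

Step 6
Reactants: 15 hexadecenyl bicycle
Product: 16 (3R,4aS,7aS)-3-hexadecyl-3,4a-dimethyl-4,4a,7,7a-tetrahydro-3H-furo[3,2-c][1,2]dioxin-6-one (target, 3S,4S,6R in polyketide numbering)
Conditions: KO2C–N=N–CO2K (excess), AcOH, CH2Cl2/MeOH, 0 °C to rt
Reagents that add atoms: none
Why: Diimide, released from the azodicarboxylate by acetic acid, transfers H2 to C8=C9 in a concerted, metal-free step that leaves the O–O bond, the lactone and all three stereocentres untouched. This is the standard way to saturate alkenes in cyclic peroxides.

## Compound list

1 | 2-methylallylmagnesium chloride | C=C(C)C[Mg]Cl | starting material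
2 | triisopropyl borate | CC(C)OB(OC(C)C)OC(C)C | starting material
3 | diisopropyl (2-methylallyl)boronate | C=C(C)CB(OC(C)C)OC(C)C | intermediate
4 | methyl (E)-4-oxopent-2-enoate | COC(=O)/C=C/C(C)=O | starting material
5 | methyl (S,E)-4-[(diisopropoxyboranyl)oxy]-4,6-dimethylhepta-2,6-dienoate | COC(=O)/C=C/[C@@](C)(OB(OC(C)C)OC(C)C)CC(C)=C | intermediate
6 | methyl (S,E)-4-hydroxy-4,6-dimethylhepta-2,6-dienoate | COC(=O)/C=C/[C@@](C)(O)CC(C)=C | intermediate
7 | C6 carbonyl oxide of methyl (S,E)-4-hydroxy-4-methyl-6-oxohept-2-enoate | COC(=O)/C=C/[C@@](C)(O)CC(C)=[O+][O-] | intermediate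
8 | methyl (4S,E)-6-hydroperoxy-4-hydroxy-6-methoxy-4-methylhept-2-enoate (both C6 epimers) | COC(=O)/C=C/[C@@](C)(O)CC(C)(OC)OO | intermediate
9 | methyl 2-[(3S,4S)-4-hydroxy-6-methoxy-4,6-dimethyl-1,2-dioxan-3-yl]acetate (both C6 epimers) | COC(=O)C[C@@H]1OOC(C)(OC)C[C@]1(C)O | intermediate
10 | (4aS,7aS)-3-methoxy-3,4a-dimethyl-4,4a,7,7a-tetrahydro-3H-furo[3,2-c][1,2]dioxin-6-one (both C6 epimers) | COC1(C)C[C@]2(C)OC(=O)C[C@@H]2OO1 | intermediate
11 | allyltrimethylsilane | C=CC[Si](C)(C)C | starting material
12 | (4aS,7aS)-3,4a-dimethyl-6-oxo-4,4a,7,7a-tetrahydro-6H-furo[3,2-c][1,2]dioxin-2-ium triflate (peroxycarbenium ion) | CC1=[O+]O[C@H]2CC(=O)O[C@@]2(C)C1.[O-]S(=O)(=O)C(F)(F)F | intermediate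
13 | (3R,4aS,7aS)-3-allyl-3,4a-dimethyl-4,4a,7,7a-tetrahydro-3H-furo[3,2-c][1,2]dioxin-6-one | C=CC[C@]1(C)C[C@]2(C)OC(=O)C[C@@H]2OO1 | intermediate
14 | 1-pentadecene | C=CCCCCCCCCCCCCC | starting material
15 | (3R,4aS,7aS)-3-[(E)-hexadec-2-en-1-yl]-3,4a-dimethyl-4,4a,7,7a-tetrahydro-3H-furo[3,2-c][1,2]dioxin-6-one | CCCCCCCCCCCCC/C=C/C[C@]1(C)C[C@]2(C)OC(=O)C[C@@H]2OO1 | intermediate
16 | (3R,4aS,7aS)-3-hexadecyl-3,4a-dimethyl-4,4a,7,7a-tetrahydro-3H-furo[3,2-c][1,2]dioxin-6-one | CCCCCCCCCCCCCCCC[C@]1(C)C[C@]2(C)OC(=O)C[C@@H]2OO1 | target

## Step count and least certain steps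

Total step count: 6. Longest linear sequence: 6 (1 → 3 → 6 → 10 → 13 → 15 → 16), or five steps counted from ketone 4.

**Step 4 (key step).**
- Most likely failure: poor facial selectivity. This happens if the two half-chairs of 12 lie closer in energy than argued, or if part of the attack runs through a twist-boat.
- Second danger: loss of the peroxide. The Lewis acid may bind O-a and start an O–O heterolysis with alkyl migration, or the ring-opened oxocarbenium ion may be trapped before it re-closes.
- Fallback: it gives up substrate control at C6, uses only known chemistry, sets out from 6 and comes back at 16.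
  - Cross-metathesis of 6 with commercial 1-heptadecene (same ruthenium catalyst as in step 5) would give methyl (S,2E,6E)-4-hydroxy-4,6-dimethyldocosa-2,6-dienoate F1.
  - Mukaiyama–Isayama peroxidation (Co(thd)2, O2, Et3SiH) would place the peroxy group on C6 and give methyl (4S,E)-4-hydroxy-4,6-dimethyl-6-(triethylsilylperoxy)docos-2-enoate F2 as both C6 epimers.
  - Fluoride would release methyl (4S,E)-6-hydroperoxy-4-hydroxy-4,6-dimethyldocos-2-enoate F3.
  - Et2NH would start the same oxa-Michael/lactonisation sequence as in step 3. This leads to 16 together with its C6 epimer (3S,4aS,7aS)-3-hexadecyl-3,4a-dimethyl-4,4a,7,7a-tetrahydro-3H-furo[3,2-c][1,2]dioxin-6-one F4, which has to be removed by chromatography.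

**Step 3.**
- Possible failures:
  - Ozone may over-oxidise the enoate.
  - The primary ozonide may cleave in the wrong direction and leave the ketone instead of the carbonyl oxide.
  - The amine may induce Kornblum–DeLaMare fragmentation at H3.
  - The material may funnel only slowly into the cis lactone.
- Fallback: it takes the peroxide oxygens from hydrogen peroxide instead of ozone, sets out from 6 and comes back at 8.
  - Lemieux–Johnson cleavage (OsO4 cat., NaIO4, 2,6-lutidine, dioxane/water) would give methyl (S,E)-4-hydroxy-4-methyl-6-oxohept-2-enoate F5. This compound is kept away from base because of retro-aldol cleavage.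
  - Acid-catalysed peroxyketalisation (urea–H2O2, Sc(OTf)3 cat., MeOH) would give 8, which is cyclised as before.

**Step 2.**
- Most likely failure: the conjugated ester makes ketone 4 more electrophilic than the usual substrates. An uncatalysed background addition may then lower the enantiomeric purity of C4, on which all later centres depend.
- Fallback: it uses a well-behaved ketone and builds ring B first. It sets out from 3 and comes back at 10.
  - The same catalysis on commercial (E)-4-phenylbut-3-en-2-one would give (S,E)-3,5-dimethyl-1-phenylhexa-1,5-dien-3-ol F6.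
  - Acryloyl chloride/Et3N/DMAP would give its acrylate (S,E)-3,5-dimethyl-1-phenylhexa-1,5-dien-3-yl acrylate F7.
  - Ring-closing metathesis would give (S)-5-methyl-5-(2-methylallyl)furan-2(5H)-one F8.
  - Ozonolysis in methanol would give (S)-5-(2-hydroperoxy-2-methoxypropyl)-5-methylfuran-2(5H)-one F9.
  - Amine-induced addition to the butenolide can only be cis and gives 10.

**Step 5.**
- Possible failures: ruthenium species may cleave the O–O bond. They may also isomerise the allyl group to a propenyl group before metathesis, which shortens the chain. Homodimerisation may consume 13.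
- Fallback: it replaces metathesis by carbonyl olefination, sets out from 13 and comes back at 16.
  - Ozonolysis of the allyl group (CH2Cl2, −78 °C, then Me2S) would give 2-[(3S,4aS,7aS)-3,4a-dimethyl-6-oxo-4,4a,7,7a-tetrahydro-3H-furo[3,2-c][1,2]dioxin-3-yl]acetaldehyde F10.
  - Wittig reaction with the ylide from commercial tetradecyltriphenylphosphonium bromide (NaHMDS, THF, −78 °C) would give (3R,4aS,7aS)-3-[(Z)-hexadec-2-en-1-yl]-3,4a-dimethyl-4,4a,7,7a-tetrahydro-3H-furo[3,2-c][1,2]dioxin-6-one F11.
  - F11 is reduced under the conditions of step 6.

## Further compounds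

F1 | step 4 | methyl (S,2E,6E)-4-hydroxy-4,6-dimethyldocosa-2,6-dienoate | CCCCCCCCCCCCCCC/C=C(\C)C[C@](C)(O)/C=C/C(=O)OC
F2 | step 4 | methyl (4S,E)-4-hydroxy-4,6-dimethyl-6-(triethylsilylperoxy)docos-2-enoate (both C6 epimers) | CCCCCCCCCCCCCCCCC(C)(OO[Si](CC)(CC)CC)C[C@](C)(O)/C=C/C(=O)OC
F3 | step 4 | methyl (4S,E)-6-hydroperoxy-4-hydroxy-4,6-dimethyldocos-2-enoate (both C6 epimers) | CCCCCCCCCCCCCCCCC(C)(OO)C[C@](C)(O)/C=C/C(=O)OC
F4 | step 4 | (3S,4aS,7aS)-3-hexadecyl-3,4a-dimethyl-4,4a,7,7a-tetrahydro-3H-furo[3,2-c][1,2]dioxin-6-one | CCCCCCCCCCCCCCCC[C@@]1(C)C[C@]2(C)OC(=O)C[C@@H]2OO1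
F5 | step 3 | methyl (S,E)-4-hydroxy-4-methyl-6-oxohept-2-enoate | COC(=O)/C=C/[C@@](C)(O)CC(C)=O
F6 | step 2 | (S,E)-3,5-dimethyl-1-phenylhexa-1,5-dien-3-ol | C=C(C)C[C@](C)(O)/C=C/c1ccccc1
F7 | step 2 | (S,E)-3,5-dimethyl-1-phenylhexa-1,5-dien-3-yl acrylate | C=CC(=O)O[C@@](C)(CC(C)=C)/C=C/c1ccccc1
F8 | step 2 | (S)-5-methyl-5-(2-methylallyl)furan-2(5H)-one | C=C(C)C[C@]1(C)OC(=O)C=C1
F9 | step 2 | (S)-5-(2-hydroperoxy-2-methoxypropyl)-5-methylfuran-2(5H)-one (both epimers at the ketal carbon) | COC(C)(OO)C[C@]1(C)OC(=O)C=C1
F10 | step 5 | 2-[(3S,4aS,7aS)-3,4a-dimethyl-6-oxo-4,4a,7,7a-tetrahydro-3H-furo[3,2-c][1,2]dioxin-3-yl]acetaldehyde | O=CC[C@]1(C)C[C@]2(C)OC(=O)C[C@@H]2OO1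
F11 | step 5 | (3R,4aS,7aS)-3-[(Z)-hexadec-2-en-1-yl]-3,4a-dimethyl-4,4a,7,7a-tetrahydro-3H-furo[3,2-c][1,2]dioxin-6-one | CCCCCCCCCCCCC/C=C\C[C@]1(C)C[C@]2(C)OC(=O)C[C@@H]2OO1
A1 | alternative 1 | (S)-5-methyl-5-(2-methylideneoctadecyl)furan-2(5H)-one | C=C(CCCCCCCCCCCCCCCC)C[C@]1(C)OC(=O)C=C1
A2 | alternative 1 | (5S)-5-(2-hydroperoxy-2-methyloctadecyl)-5-methylfuran-2(5H)-one (both C6 epimers) | CCCCCCCCCCCCCCCCC(C)(OO)C[C@]1(C)OC(=O)C=C1
A3 | alternative 2 | (3E,5E)-4,6-dimethyldocosa-3,5-dienoic acid | CCCCCCCCCCCCCCCC/C(C)=C/C(C)=C/CC(=O)O
A4 | alternative 2 | 2-[(3S,6R)-6-hexadecyl-4,6-dimethyl-3,6-dihydro-1,2-dioxin-3-yl]acetic acid (formed as the racemate, useful enantiomer drawn) | CCCCCCCCCCCCCCCC[C@]1(C)C=C(C)[C@H](CC(=O)O)OO1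
A5 | alternative 3 | (S)-2-hexadecyl-2-methyloxetane | CCCCCCCCCCCCCCCC[C@@]1(C)CCO1
A6 | alternative 3 | (R)-3-hydroperoxy-3-methylnonadecan-1-ol | CCCCCCCCCCCCCCCC[C@@](C)(OO)CCO
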